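The route rests on cutting the dimethylpyran ring of the chromene at two bonds at once: the bond from the pyran oxygen to ring A and the bond between the two olefinic CH carbons. The pyran fragment O–C(CH3)2–CH then is a 1,3-dianion, a β-lithio alkoxide, and ring A a 1,3-dielectrophile, an ortho-fluorobenzaldehyde. The key step exploits that the oxygen-bearing carbon of ring A lies para to the acyl-bearing carbon (carried as a nitrile) and ortho to the carbon that holds the pyran CH: carbon adds to the aldehyde, the tertiary alkoxide displaces fluoride, and elimination in the same flask gives the chromene. Methyl Grignard addition and a Claisen–Schmidt condensation with the prenylated aldehyde complete the chalcone.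

Key step: step 3

Remark: the lithium alkoxide intermediates of step 3 are listed as their neutral alcohols, and the olefinic bond of the pyran ring is first made as a single bond and desaturated in the same flask.

Step 1
Reactants: 1 4-fluoro-2-hydroxybenzonitrile
Product: 2 4-fluoro-2-(methoxymethoxy)benzonitrile
Conditions: MOMCl, i-Pr2NEt, CH2Cl2, 0 °C to rt
Reagents that add atoms: chloromethyl methyl ether (MOMCl), COCCl
Why: Williamson-type O-alkylation of the acidic cyanophenol with the α-chloro ether should be clean and installs an acetal that later directs the metalation and keeps ring A electron-poor.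

Step 2
Reactants: 2 4-fluoro-2-(methoxymethoxy)benzonitrile
Product: 4 4-fluoro-3-formyl-2-(methoxymethoxy)benzonitrile, via arylmagnesium chloride 3 (not isolated)
Conditions: TMPMgCl·LiCl, THF, −20 to 0 °C; then DMF, 0 °C to rt; aq. NH4Cl
Reagents that add atoms: N,N-dimethylformamide (DMF), CN(C)C=O
Why: Directed ortho-metalation should occur at the C–H flanked by fluorine and the methoxymethoxy group, the most acidic and doubly coordinated site, with a hindered magnesium amide that leaves the nitrile alone, and the arylmagnesium is then formylated by DMF (formylation of an aryl organometallic with a formamide).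

Step 3
Reactants: 4 4-fluoro-3-formyl-2-(methoxymethoxy)benzonitrile; 5 1-chloro-2-methylpropan-2-ol
Product: 10 5-(methoxymethoxy)-2,2-dimethyl-2H-chromene-6-carbonitrile, via β-lithio alkoxide 6 (not isolated), via diol dialkoxide 7 (not isolated), via chromanol alkoxide 8 (not isolated), via mesylate 9 (not isolated)
Conditions: 5, n-BuLi, THF, −78 °C; lithium naphthalenide (LiC10H8, 2.0 equiv, no excess), −78 °C; then 4, −78 °C; DMPU, −78 to 55 °C; then MsCl, 0 °C; DBU, rt to 40 °C
Reagents that add atoms: none
Why: The chlorohydrin is deprotonated and its C–Cl bond reductively lithiated to the β-lithio alkoxide 6, whose carbanion adds to the aldehyde of 4 at −78 °C to make the bond between the two future olefinic carbons of the pyran ring, after which warming in DMPU lets the tertiary alkoxide of 7 displace fluoride by addition–elimination (SNAr) to make the aryl–oxygen bond. The remaining benzylic alkoxide of 8 is mesylated in the same flask and loses methanesulfonic acid under DBU (E1/E2 through a benzylic cation or ion pair stabilised by both ortho oxygens), which turns the new C–C single bond into the chromene double bond. The closest known reaction types are the addition of β-oxido organolithium reagents to aldehydes to give 1,3-diols and the closure of chromans by intramolecular SNAr of 3-(2-fluoroaryl)propanol alkoxides. The pyran ring closes in a 6-exo-trig mode onto the fluorine-bearing ipso carbon through a Meisenheimer intermediate stabilised by the para nitrile. The only new stereocenter, the carbinol carbon of 7 and 8, forms racemic without control and is erased by the elimination, so no control is needed. The step needs carbanion attack on the aldehyde and not on the nitrile or the C–F carbon, secured by the low temperature and the absence of excess radical anion, and it needs the alkoxide to displace fluoride and not the methoxymethoxy group on the other ortho carbon, secured by the far better nucleofugality of fluoride and its para relation to the nitrile, while the benzylic alkoxide cannot reach either carbon without forming a four-membered ring.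

Step 4
Reactants: 10 5-(methoxymethoxy)-2,2-dimethyl-2H-chromene-6-carbonitrile
Product: 13 1-(5-hydroxy-2,2-dimethyl-2H-chromen-6-yl)ethan-1-one, via ketimine 11 (not isolated), via MOM-protected ketone 12 (not isolated)
Conditions: MeMgBr, THF/toluene, 0 to 65 °C; then 2 M aq. HCl, THF, 45 °C
Reagents that add atoms: methylmagnesium bromide, C[Mg]Br; water, O
Why: Grignard addition to the nitrile stops at the magnesium ketimine, and aqueous acid then hydrolyses the imine to the methyl ketone and cleaves the methoxymethyl acetal, a deprotection favoured by the hydrogen bond of the ortho-hydroxy ketone (nitrile-to-ketone Grignard synthesis followed by acetal hydrolysis).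

Step 5
Reactants: 14 4-hydroxybenzaldehyde; 15 1-bromo-3-methylbut-2-ene (prenyl bromide)
Product: 16 4-hydroxy-3-(3-methylbut-2-en-1-yl)benzaldehyde
Conditions: KOH, H2O, rt
Reagents that add atoms: none
Why: In water the phenoxide oxygen is strongly solvated, so SN2 attack of the ortho carbon on the primary allylic bromide competes and the dienone tautomerises to the ortho-prenyl phenol (phenoxide C-alkylation).

Step 6
Reactants: 13 1-(5-hydroxy-2,2-dimethyl-2H-chromen-6-yl)ethan-1-one; 16 4-hydroxy-3-(3-methylbut-2-en-1-yl)benzaldehyde
Product: 17 paratocarpin B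
Conditions: KOH (50% aq., excess), EtOH, 0 °C to rt; then dilute HCl to pH 5
Reagents that add atoms: none
Why: In this Claisen–Schmidt aldol condensation the ketone enolate adds to the aldehyde and E1cB loss of hydroxide gives the conjugated enone, whose E geometry is the thermodynamically favoured one set in the reversible elimination.

Compound list
1 | 4-fluoro-2-hydroxybenzonitrile | N#Cc1ccc(F)cc1O | starting material
2 | 4-fluoro-2-(methoxymethoxy)benzonitrile | COCOc1cc(F)ccc1C#N | intermediate
3 | [3-cyano-6-fluoro-2-(methoxymethoxy)phenyl]magnesium chloride | COCOc1c(C#N)ccc(F)c1[Mg]Cl | intermediate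
4 | 4-fluoro-3-formyl-2-(methoxymethoxy)benzonitrile | COCOc1c(C#N)ccc(F)c1C=O | intermediate
5 | 1-chloro-2-methylpropan-2-ol | CC(C)(O)CCl | starting material
6 | lithium 1-lithio-2-methylpropan-2-olate | [Li]CC(C)(C)O[Li] | intermediate
7 | 4-fluoro-3-(1,3-dihydroxy-3-methylbutyl)-2-(methoxymethoxy)benzonitrile (racemic, present as its dilithium dialkoxide) | COCOc1c(C#N)ccc(F)c1C(O)CC(C)(C)O | intermediate
8 | 4-hydroxy-5-(methoxymethoxy)-2,2-dimethyl-3,4-dihydro-2H-chromene-6-carbonitrile (racemic, present as its lithium alkoxide) | COCOc1c(C#N)ccc2OC(C)(C)CC(O)c12 | intermediate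
9 | 6-cyano-5-(methoxymethoxy)-2,2-dimethyl-3,4-dihydro-2H-chromen-4-yl methanesulfonate (racemic) | COCOc1c(C#N)ccc2OC(C)(C)CC(OS(C)(=O)=O)c12 | intermediate
10 | 5-(methoxymethoxy)-2,2-dimethyl-2H-chromene-6-carbonitrile | COCOc1c(C#N)ccc2OC(C)(C)C=Cc12 | intermediate
11 | 1-[5-(methoxymethoxy)-2,2-dimethyl-2H-chromen-6-yl]ethan-1-imine | COCOc1c(C(C)=N)ccc2OC(C)(C)C=Cc12 | intermediate
12 | 1-[5-(methoxymethoxy)-2,2-dimethyl-2H-chromen-6-yl]ethan-1-one | COCOc1c(C(C)=O)ccc2OC(C)(C)C=Cc12 | intermediate
13 | 1-(5-hydroxy-2,2-dimethyl-2H-chromen-6-yl)ethan-1-one | CC(=O)c1ccc2OC(C)(C)C=Cc2c1O | intermediate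
14 | 4-hydroxybenzaldehyde | O=Cc1ccc(O)cc1 | starting material
15 | 1-bromo-3-methylbut-2-ene | CC(C)=CCBr | starting material
16 | 4-hydroxy-3-(3-methylbut-2-en-1-yl)benzaldehyde | CC(C)=CCc1cc(C=O)ccc1O | intermediate
17 | paratocarpin B, (E)-1-(5-hydroxy-2,2-dimethyl-2H-chromen-6-yl)-3-[4-hydroxy-3-(3-methylbut-2-en-1-yl)phenyl]prop-2-en-1-one | CC(C)=CCc1cc(/C=C/C(=O)c2ccc3c(c2O)C=CC(C)(C)O3)ccc1O | target

Total step count: 6. Longest linear sequence: 5 steps (steps 1, 2, 3, 4 and 6); step 5 supplies the second fragment.

Steps most likely to fail

Step 3. The β-lithio alkoxide may lose lithium oxide to isobutene before it adds. The aggregated lithium alkoxide may also displace fluoride too slowly, so that mesylation meets an open-chain diol. The fallback sets out from 4, returns at 10, and closes the two ring bonds in separate operations. Fluoride of 4 is displaced by the potassium alkoxide of 2-methylbut-3-en-2-ol (KN(SiMe3)2, THF, −40 to 0 °C) in an SNAr etherification, which should give 3-formyl-2-(methoxymethoxy)-4-[(2-methylbut-3-en-2-yl)oxy]benzonitrile F1. Wittig methylenation of the aldehyde (Ph3PCH3Br, KOtBu, THF, 0 °C) should give 3-ethenyl-2-(methoxymethoxy)-4-[(2-methylbut-3-en-2-yl)oxy]benzonitrile F2. Ring-closing metathesis of the styrene with the tertiary allyl ether (second-generation Grubbs catalyst, CH2Cl2, 40 °C) should then give 10.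

Step 6. The aldehyde 16 is deprotonated to its phenoxide under the basic conditions, which lowers its electrophilicity, so the aldol addition may stall. The 2'-hydroxychalcone may also cyclise in part to the flavanone on long exposure to base. The fallback sets out from 16 and returns at 17. The phenol of 16 is protected (MOMCl, i-Pr2NEt, CH2Cl2), which should give 4-(methoxymethoxy)-3-(3-methylbut-2-en-1-yl)benzaldehyde F3. Claisen–Schmidt condensation of this non-ionisable aldehyde with 13 (KOH, EtOH, rt) should give (E)-1-(5-hydroxy-2,2-dimethyl-2H-chromen-6-yl)-3-[4-(methoxymethoxy)-3-(3-methylbut-2-en-1-yl)phenyl]prop-2-en-1-one F4. Brief acetal hydrolysis (2 M aq. HCl, THF, 40 °C) should then release 17.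

Step 5. O-alkylation and double alkylation compete with ortho-C-alkylation of the ambident phenoxide, so little of the mono-C-prenyl product may form. The fallback sets out from 14 and returns at 16. Bromination ortho to the hydroxyl group (Br2, AcOH, rt) should give 3-bromo-4-hydroxybenzaldehyde F5. Stille coupling with tributyl(3-methylbut-2-en-1-yl)stannane (Pd(PPh3)4, DMF, 90 °C) should then place the prenyl group at the brominated carbon and give 16.

Further compounds
F1 | step 3 | 3-formyl-2-(methoxymethoxy)-4-[(2-methylbut-3-en-2-yl)oxy]benzonitrile | COCOc1c(C#N)ccc(OC(C)(C)C=C)c1C=O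
F2 | step 3 | 3-ethenyl-2-(methoxymethoxy)-4-[(2-methylbut-3-en-2-yl)oxy]benzonitrile | COCOc1c(C#N)ccc(OC(C)(C)C=C)c1C=C
F3 | step 6 | 4-(methoxymethoxy)-3-(3-methylbut-2-en-1-yl)benzaldehyde | CC(C)=CCc1cc(C=O)ccc1OCOC
F4 | step 6 | (E)-1-(5-hydroxy-2,2-dimethyl-2H-chromen-6-yl)-3-[4-(methoxymethoxy)-3-(3-methylbut-2-en-1-yl)phenyl]prop-2-en-1-one | CC(C)=CCc1cc(/C=C/C(=O)c2ccc3c(c2O)C=CC(C)(C)O3)ccc1OCOC
F5 | step 5 | 3-bromo-4-hydroxybenzaldehyde | O=Cc1ccc(O)c(Br)c1
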